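The route rests on cutting the bond between C6 of ring A and the benzylic carbon C3' of the hexanoic acid chain. C6 lies between the C5 oxygen and the C7 methoxy group and carries a β-aryl carbonyl unit, so this bond is the retron of a phenol ortho-carbon adding to (E)-hex-2-enal. One operation joins 3,5-dimethoxy-4-prenylphenol to the enal under a chiral secondary amine, sets the C3' stereocentre and closes a lactol that masks the C5 oxygen and the acid. The precursor is symmetric: both free ring carbons are equivalent ortho positions and the prenyl group already sits at the future C8. The chromanone ring is added afterwards.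

Key step: step 4

Remark: unprimed locants in the overview follow the chromanone numbering of the target (C3' is the benzylic carbon of the acid chain); compounds 8–14 use chroman numbering (O1, C2 lactol or lactone carbon, C4 propyl-bearing carbon) and 15–16 use pyrano[2,3-f]chromene numbering (lactone O1/C2, C4, ring oxygen O7, methyl-bearing C8 and C9, ketone C10).

Step 1
Reactants: 1 3,5-dimethoxyphenol
Product: 2 (3,5-dimethoxyphenoxy)triisopropylsilane
Conditions: i-Pr3SiCl, imidazole, DMF, rt
Reagents that add atoms: triisopropylsilyl chloride, CC(C)[Si](Cl)(C(C)C)C(C)C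
Why: Silylation of the phenol (substitution at silicon, imidazole as base) masks the acidic OH for the lithiation, and the bulky triisopropylsilyl group neither directs metalation to its own ortho carbon nor migrates to carbon.

Step 2
Reactants: 2 (3,5-dimethoxyphenoxy)triisopropylsilane; 3 prenyl bromide (1-bromo-3-methylbut-2-ene)
Product: 5 [3,5-dimethoxy-4-(3-methylbut-2-enyl)phenoxy]triisopropylsilane, via aryllithium 4 (not isolated)
Conditions: n-BuLi, THF, 0 °C → rt; CuBr·SMe2 (10 mol%), then 3, −78 °C → rt
Reagents that add atoms: none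
Why: Directed ortho-metalation should take place at the carbon flanked by both methoxy groups, and copper-catalysed SN2 allylation of the aryllithium with the primary bromide should give the linear prenyl arene.

Step 3
Reactants: 5 [3,5-dimethoxy-4-(3-methylbut-2-enyl)phenoxy]triisopropylsilane
Product: 6 3,5-dimethoxy-4-(3-methylbut-2-enyl)phenol
Conditions: Bu4NF, THF, 0 °C → rt; H2O
Reagents that add atoms: none
Why: Fluoride-mediated desilylation cleaves the aryl silyl ether (strong Si–F bond) and leaves the methyl ethers and the prenyl group untouched.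

Step 4
Reactants: 6 3,5-dimethoxy-4-(3-methylbut-2-enyl)phenol; 7 (E)-hex-2-enal
Product: 9 (4R)-5,7-dimethoxy-6-(3-methylbut-2-enyl)-4-propylchroman-2-ol (both C2 epimers), via hydroxy aldehyde 8 (not isolated)
Conditions: (S)-2-[diphenyl(trimethylsilyloxy)methyl]pyrrolidine (20 mol%), PhCO2H (20 mol%), PhMe, 0 °C → rt
Reagents that add atoms: none
Why: The amine condenses with 7 to an (E)-iminium ion, a ring carbon of 6 ortho to the hydroxyl group (and ortho/para to the methoxy groups) adds to its β-carbon, rearomatisation and hydrolysis of the enamine release hydroxy aldehyde 8 and the catalyst, and 8 closes to lactol 9. The closest known reaction type is the iminium-catalysed asymmetric Friedel–Crafts alkylation of electron-rich phenols and naphthols with enals, which gives 4-substituted chroman-2-ols. The six-membered lactol ring closes by 6-exo-trig attack of the phenol oxygen on the aldehyde carbonyl, a reversible hemiacetalisation that also withdraws the aldehyde from further amine chemistry. The C4 stereocentre is set by the catalyst: the diphenyl(silyloxy)methyl group of the S-configured pyrrolidine shields the Si face of the iminium β-carbon, so the arene adds to the Re face and C4 becomes R. The step needs carbon rather than oxygen alkylation at a single ortho site, and the substrate secures this because its two free ring carbons are equivalent by symmetry, the para position is blocked by the prenyl group, oxygen addition is reversible, and after one alkylation the hydroxyl group is tied up in the lactol.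

Step 5
Reactants: 9 (4R)-5,7-dimethoxy-6-(3-methylbut-2-enyl)-4-propylchroman-2-ol
Product: 10 (4R)-5,7-dimethoxy-6-(3-methylbut-2-enyl)-4-propylchroman-2-one
Conditions: PhI(OAc)2, 2,2,6,6-tetramethylpiperidin-1-oxyl (10 mol%), CH2Cl2, rt
Reagents that add atoms: none
Why: Oxoammonium-mediated oxidation of the lactol hydroxyl with PhI(OAc)2 as terminal oxidant should convert both C2 epimers into one lactone without touching the trisubstituted alkene or the non-enolisable C4 stereocentre.

Step 6
Reactants: 10 (4R)-5,7-dimethoxy-6-(3-methylbut-2-enyl)-4-propylchroman-2-one; 11 tigloyl chloride [(E)-2-methylbut-2-enoyl chloride]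
Product: 12 (4R)-5,7-dimethoxy-8-[(E)-2-methylbut-2-enoyl]-6-(3-methylbut-2-enyl)-4-propylchroman-2-one
Conditions: SnCl4, 2,6-di-tert-butyl-4-methylpyridine, CH2Cl2, −78 → 0 °C
Reagents that add atoms: none
Why: Friedel–Crafts acylation can only take place at C8, the single remaining ring C–H, which is ortho to the C7 and para to the C5 methoxy group, and the hindered pyridine removes the HCl that would otherwise add to the prenyl double bond.

Step 7
Reactants: 12 (4R)-5,7-dimethoxy-8-[(E)-2-methylbut-2-enoyl]-6-(3-methylbut-2-enyl)-4-propylchroman-2-one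
Product: 14 (4R)-7-hydroxy-5-methoxy-8-[(E)-2-methylbut-2-enoyl]-6-(3-methylbut-2-enyl)-4-propylchroman-2-one, via dichloroboryl aryl ether 13 (not isolated)
Conditions: BCl3, CH2Cl2, −78 → 0 °C; H2O, 0 °C
Reagents that add atoms: none
Why: Chelation-controlled aryl methyl ether cleavage: boron binds the ketone oxygen and the adjacent C7 methoxy oxygen in a six-membered chelate and chloride removes that methyl group by SN2 displacement, whereas the C5 methoxy group has no carbonyl neighbour and should stay.

Step 8
Reactants: 14 (4R)-7-hydroxy-5-methoxy-8-[(E)-2-methylbut-2-enoyl]-6-(3-methylbut-2-enyl)-4-propylchroman-2-one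
Product: 15 (4R,8S,9R)-5-methoxy-8,9-dimethyl-6-(3-methylbut-2-enyl)-4-propyl-3,4,8,9-tetrahydropyrano[2,3-f]chromene-2,10-dione (cis-dimethyl)
Conditions: quinidine (20 mol%), PhCl, rt
Reagents that add atoms: none
Why: Cinchona alkaloid-catalysed asymmetric intramolecular oxa-Michael addition (6-endo-trig) of an ortho-tigloyl phenol: the quinuclidine nitrogen deprotonates the phenol and the chiral ion pair delivers the phenoxide to one face of the enone β-carbon, quinidine being chosen as the pseudoenantiomer expected to give 8S, and kinetic protonation of the enol places the C9 methyl cis to the C8 methyl (9R); any trans isomer formed has the same C8 configuration and converges in step 9.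

Step 9
Reactants: 15 (4R,8S,9R)-5-methoxy-8,9-dimethyl-6-(3-methylbut-2-enyl)-4-propyl-3,4,8,9-tetrahydropyrano[2,3-f]chromene-2,10-dione
Product: 16 (4R,8S,9S)-5-methoxy-8,9-dimethyl-6-(3-methylbut-2-enyl)-4-propyl-3,4,8,9-tetrahydropyrano[2,3-f]chromene-2,10-dione (trans-dimethyl)
Conditions: MgI2, Et3N, CH2Cl2, rt
Reagents that add atoms: none
Why: Soft enolisation (magnesium chelate, amine base) epimerises only the ketone α-carbon C9 to the thermodynamically preferred trans arrangement with both methyl groups equatorial (9S), while C8 and C4 carry no acidic hydrogen and should keep their configuration.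

Step 10
Reactants: 16 (4R,8S,9S)-5-methoxy-8,9-dimethyl-6-(3-methylbut-2-enyl)-4-propyl-3,4,8,9-tetrahydropyrano[2,3-f]chromene-2,10-dione
Product: 17 (3R)-3-[(2S,3S)-5-hydroxy-7-methoxy-2,3-dimethyl-8-(3-methylbut-2-enyl)-4-oxochroman-6-yl]hexanoic acid
Conditions: LiOH·H2O, THF/H2O, 0 °C; then 1 M HCl to pH 3, 0 °C
Reagents that add atoms: lithium hydroxide, [Li+].[OH-]
Why: Saponification of the aryl ester (lactone) is fast at 0 °C and frees the carboxylic acid and the C5 phenol (target numbering), which is then hydrogen-bonded to the C4 ketone, while the cold, short exposure to base is meant to leave the enolisable C3 centre of the trans chromanone unchanged.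

Compound list
1 | 3,5-dimethoxyphenol | COc1cc(O)cc(OC)c1 | starting material
2 | (3,5-dimethoxyphenoxy)triisopropylsilane | COc1cc(O[Si](C(C)C)(C(C)C)C(C)C)cc(OC)c1 | intermediate
3 | prenyl bromide (1-bromo-3-methylbut-2-ene) | CC(C)=CCBr | starting material
4 | [2,6-dimethoxy-4-(triisopropylsilyloxy)phenyl]lithium (not isolated) | [Li]c1c(OC)cc(O[Si](C(C)C)(C(C)C)C(C)C)cc1OC | intermediate
5 | [3,5-dimethoxy-4-(3-methylbut-2-enyl)phenoxy]triisopropylsilane | COc1cc(O[Si](C(C)C)(C(C)C)C(C)C)cc(OC)c1CC=C(C)C | intermediate
6 | 3,5-dimethoxy-4-(3-methylbut-2-enyl)phenol | COc1cc(O)cc(OC)c1CC=C(C)C | intermediate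
7 | (E)-hex-2-enal | CCC/C=C/C=O | starting material
8 | (3R)-3-[6-hydroxy-2,4-dimethoxy-3-(3-methylbut-2-enyl)phenyl]hexanal (not isolated) | CCC[C@H](CC=O)c1c(O)cc(OC)c(CC=C(C)C)c1OC | intermediate
9 | (4R)-5,7-dimethoxy-6-(3-methylbut-2-enyl)-4-propylchroman-2-ol (both C2 epimers) | CCC[C@@H]1CC(O)Oc2cc(OC)c(CC=C(C)C)c(OC)c12 | intermediate
10 | (4R)-5,7-dimethoxy-6-(3-methylbut-2-enyl)-4-propylchroman-2-one | CCC[C@@H]1CC(=O)Oc2cc(OC)c(CC=C(C)C)c(OC)c12 | intermediate
11 | tigloyl chloride [(E)-2-methylbut-2-enoyl chloride] | C/C=C(\C)C(=O)Cl | starting material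
12 | (4R)-5,7-dimethoxy-8-[(E)-2-methylbut-2-enoyl]-6-(3-methylbut-2-enyl)-4-propylchroman-2-one | CCC[C@@H]1CC(=O)Oc2c(C(=O)/C(C)=C/C)c(OC)c(CC=C(C)C)c(OC)c12 | intermediate
13 | (4R)-7-(dichloroboryloxy)-5-methoxy-8-[(E)-2-methylbut-2-enoyl]-6-(3-methylbut-2-enyl)-4-propylchroman-2-one (not isolated) | CCC[C@@H]1CC(=O)Oc2c(C(=O)/C(C)=C/C)c(OB(Cl)Cl)c(CC=C(C)C)c(OC)c12 | intermediate
14 | (4R)-7-hydroxy-5-methoxy-8-[(E)-2-methylbut-2-enoyl]-6-(3-methylbut-2-enyl)-4-propylchroman-2-one | CCC[C@@H]1CC(=O)Oc2c(C(=O)/C(C)=C/C)c(O)c(CC=C(C)C)c(OC)c12 | intermediate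
15 | (4R,8S,9R)-5-methoxy-8,9-dimethyl-6-(3-methylbut-2-enyl)-4-propyl-3,4,8,9-tetrahydropyrano[2,3-f]chromene-2,10-dione (cis-2,3-dimethylchromanone fused to the dihydrocoumarin lactone) | CCC[C@@H]1CC(=O)Oc2c1c(OC)c(CC=C(C)C)c1c2C(=O)[C@H](C)[C@H](C)O1 | intermediate
16 | (4R,8S,9S)-5-methoxy-8,9-dimethyl-6-(3-methylbut-2-enyl)-4-propyl-3,4,8,9-tetrahydropyrano[2,3-f]chromene-2,10-dione (trans isomer) | CCC[C@@H]1CC(=O)Oc2c1c(OC)c(CC=C(C)C)c1c2C(=O)[C@@H](C)[C@H](C)O1 | intermediate
17 | (3R)-3-[(2S,3S)-5-hydroxy-7-methoxy-2,3-dimethyl-8-(3-methylbut-2-enyl)-4-oxochroman-6-yl]hexanoic acid | CCC[C@H](CC(=O)O)c1c(O)c2c(c(CC=C(C)C)c1OC)O[C@@H](C)[C@H](C)C2=O | target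

Total step count: 10. Longest linear sequence: 10 steps (1 → 17).

Steps most likely to fail

Step 4. The carbon–carbon bond formation may be slow, because the prenyl group pushes both methoxy groups toward the reacting ring carbons and an aliphatic iminium ion is a weaker electrophile than a cinnamyl one. Enantiofacial control may then be lost to a racemic acid-promoted background addition. The fallback sets the stereocentre by reduction instead of by arene addition and sets out from phenol 6. Esterification with hex-2-ynoic acid (DCC, DMAP, CH2Cl2) would give 3,5-dimethoxy-4-(3-methylbut-2-enyl)phenyl hex-2-ynoate F1. Gold-catalysed intramolecular hydroarylation (Ph3PAuCl, AgSbF6, CH2Cl2) would close it to 5,7-dimethoxy-6-(3-methylbut-2-enyl)-4-propylchromen-2-one F2; both ortho carbons are again equivalent. Copper hydride-catalysed asymmetric 1,4-reduction of F2 (Cu(OAc)2, the DTBM-SEGPHOS antipode that delivers hydride to give 4R, (EtO)2MeSiH, t-BuOH, PhMe) leaves the prenyl alkene alone and comes back to the route at lactone 10.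

Step 6. The acid released during acylation may protonate the prenyl double bond (hydrochlorination or cation-driven cyclisation), or acylation may not occur at the crowded ring carbon. The fallback brings in the carbonyl carbon under non-protic conditions and adds the chain afterwards; it sets out from lactone 10. Vilsmeier–Haack formylation (POCl3, DMF; aqueous NaOAc) would give (4R)-5,7-dimethoxy-6-(3-methylbut-2-enyl)-2-oxo-4-propylchroman-8-carbaldehyde F3. Nozaki–Hiyama–Kishi addition of (E)-2-bromobut-2-ene (CrCl2, NiCl2 cat., DMF), which is selective for the aldehyde over the lactone, would give (4R)-8-[(E)-1-hydroxy-2-methylbut-2-enyl]-5,7-dimethoxy-6-(3-methylbut-2-enyl)-4-propylchroman-2-one F4. Oxidation of the allylic, benzylic alcohol (MnO2, CH2Cl2) comes back to the route at enone 12.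

Step 8. Facial discrimination in the conjugate addition may be poor, because the phenol is flanked by the prenyl group, and the C8 configuration may erode through reversible ring opening. The fallback sets C8 by SN2 inversion of a carbinol instead of by face-selective addition and sets out from lactone 10.
- Acylation with propanoyl chloride under the conditions of step 6 would give (4R)-5,7-dimethoxy-6-(3-methylbut-2-enyl)-8-propanoyl-4-propylchroman-2-one F5.
- Demethylation with BCl3 as in step 7 would give (4R)-7-hydroxy-5-methoxy-6-(3-methylbut-2-enyl)-8-propanoyl-4-propylchroman-2-one F6.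
- A syn-selective titanium enolate aldol addition (TiCl4, i-Pr2NEt, CH2Cl2, −78 °C; MeCHO) would give (4R)-7-hydroxy-8-[(2S,3R)-3-hydroxy-2-methylbutanoyl]-5-methoxy-6-(3-methylbut-2-enyl)-4-propylchroman-2-one F7 together with its (2R,3S)-syn diastereomer (4R)-7-hydroxy-8-[(2R,3S)-3-hydroxy-2-methylbutanoyl]-5-methoxy-6-(3-methylbut-2-enyl)-4-propylchroman-2-one F8.
- F7 and F8 would be separated by chromatography, or F8 removed by lipase-mediated acetylation.
- Mitsunobu cyclisation of F7 (PPh3, DIAD, THF, 0 °C) inverts the carbinol carbon and comes back to the route at trans lactone 16, so that step 9 is not needed.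

Further compounds
F1 | step 4 | 3,5-dimethoxy-4-(3-methylbut-2-enyl)phenyl hex-2-ynoate | CCCC#CC(=O)Oc1cc(OC)c(CC=C(C)C)c(OC)c1
F2 | step 4 | 5,7-dimethoxy-6-(3-methylbut-2-enyl)-4-propylchromen-2-one | CCCC1=CC(=O)Oc2cc(OC)c(CC=C(C)C)c(OC)c12
F3 | step 6 | (4R)-5,7-dimethoxy-6-(3-methylbut-2-enyl)-2-oxo-4-propylchroman-8-carbaldehyde | CCC[C@@H]1CC(=O)Oc2c(C=O)c(OC)c(CC=C(C)C)c(OC)c12
F4 | step 6 | (4R)-8-[(E)-1-hydroxy-2-methylbut-2-enyl]-5,7-dimethoxy-6-(3-methylbut-2-enyl)-4-propylchroman-2-one (both carbinol epimers) | CCC[C@@H]1CC(=O)Oc2c(C(O)/C(C)=C/C)c(OC)c(CC=C(C)C)c(OC)c12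
F5 | step 8 | (4R)-5,7-dimethoxy-6-(3-methylbut-2-enyl)-8-propanoyl-4-propylchroman-2-one | CCC[C@@H]1CC(=O)Oc2c(C(=O)CC)c(OC)c(CC=C(C)C)c(OC)c12
F6 | step 8 | (4R)-7-hydroxy-5-methoxy-6-(3-methylbut-2-enyl)-8-propanoyl-4-propylchroman-2-one | CCC[C@@H]1CC(=O)Oc2c(C(=O)CC)c(O)c(CC=C(C)C)c(OC)c12
F7 | step 8 | (4R)-7-hydroxy-8-[(2S,3R)-3-hydroxy-2-methylbutanoyl]-5-methoxy-6-(3-methylbut-2-enyl)-4-propylchroman-2-one | CCC[C@@H]1CC(=O)Oc2c(C(=O)[C@@H](C)[C@@H](C)O)c(O)c(CC=C(C)C)c(OC)c12
F8 | step 8 | (4R)-7-hydroxy-8-[(2R,3S)-3-hydroxy-2-methylbutanoyl]-5-methoxy-6-(3-methylbut-2-enyl)-4-propylchroman-2-one | CCC[C@@H]1CC(=O)Oc2c(C(=O)[C@H](C)[C@H](C)O)c(O)c(CC=C(C)C)c(OC)c12
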